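Temperature first: count how many reagent lifetimes each flask gets in its 25 min.

| flask | starting material | reagent | second substrate | catalyst | temperature | remark | time |
|---|---|---|---|---|---|---|---|
| elm | 0.25 M | 0.084 M | 0.25 M | 12 mM | 30 °C | run made earlier |  |
| oak | 0.25 M | 0.19 M | 0.25 M | 12 mM | 52 °C | run made earlier |  |
| alder | 0.25 M | 0.125 M | 0.25 M | 18 mM | 30 °C | run made earlier |  |
| alpha | 0.25 M | 0.125 M | 0.250 M | 12 mM |  | at 60 °C until 8.0 min, from then on at 20 °C | 25 min |
| beta | 0.25 M | 0.125 M | 0.250 M | 12 mM | 20 °C |  | 25 min |
| delta | 0.25 M | 0.125 M | 0.250 M | 12 mM | 60 °C |  | 25 min |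
| gamma | 0.25 M | 0.125 M | 0.250 M | 12 mM | 40 °C |  | 25 min |

| elm: time / min | elm: target / % | oak: time / min | oak: target / % | alder: time / min | alder: target / % |
|---|---|---|---|---|---|
| 1.33 | 1.6 | 0.250 | 2.3 | 2.50 | 3.2 |
| 3.00 | 1.9 | 0.667 | 4.0 | 5.00 | 6.7 |
| 6.00 | 3.1 | 1.33 | 7.9 | 8.00 | 10.0 |
| 10.0 | 6.2 | 3.00 | 14.5 | 10.0 | 11.5 |

(standard deviation of a reading: 0.5 percentage points)

* the flask with the highest amount of target, in percent of the starting material charged ("all alike" if they lie within 1.5 percentage points) (alpha / beta / delta / gamma / all alike)
* final target, as a percentage of the starting material charged, in alpha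
* final target, as a percentage of the starting material charged, in beta
* final target, as a percentage of the starting material charged, in delta
* final target, as a percentage of the starting material charged, in gamma



Starting material and reagent meet on the catalyst to give target; take one reagent per target. Reagent is the limiting reagent, so in these recipes the curve runs towards a ceiling of 50.0% of the starting material charged. Two landmarks draw it: the starting slope, and the fill time, which is the ceiling divided by that slope. While reagent stays below the 0.25 M of starting material, it raises ceiling and slope together, so the reckoning gives the same fill time at any such charge. Read it off the early readings: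

elm, 30 °C: 54.2 min

alder, 30 °C, scaled to 12 mM of catalyst: 56.0 min

oak, 52 °C: 12.8 min

Alder and oak give an activation energy of 55.0 kJ mol⁻¹. So 7.85 min is the fill time at 60 °C, the ceiling over the starting slope, against 27.9 min at 40 °C and 118 min at 20 °C.

Now count fill times; target is the ceiling times (1 − exp(−count)):

delta: count 3.18, target 47.9%

alpha: count 1.16, target 34.4%

gamma: count 0.896, target 29.6%

beta: count 0.212, target 9.56%

Watch alpha at 8.0 min: it rides delta's curve to that kink, then its slope drops by a factor of 15.0. Oak's last reading, 14.5%, lies 1.4 percentage points under its curve, against a scatter of 0.5 points, so expect delta to fall short of its figure. I expect delta highest, since its count is larger.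

The forecast also names delta, but gives alpha 20.5%, beta 8.5%, delta 22% and gamma 19%, lower than my marks in delta, on the ground that “Alder and oak both curve faster than reagent loss explains”.

The flasks give alpha 25.0%, beta 10.3%, delta 30.0% and gamma 24.8%, so delta holds more than the others.

    starting material + reagent + catalyst → catalyst + target (k = 46.2 M⁻² min⁻¹, Ea = 53.0 kJ mol⁻¹)
    second substrate + reagent + catalyst → catalyst + second product (k = 5.54 M⁻² min⁻¹, Ea = 51.0 kJ mol⁻¹)
    target ⇌ isomer of the product (K = 0.630, k = 0.00370 min⁻¹, Ea = 105 kJ mol⁻¹, ΔH = −37.0 kJ mol⁻¹)
    2 reagent → self-condensation product (k = 0.379 M⁻¹ min⁻¹, Ea = 82.0 kJ mol⁻¹)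
    (constants at 60 °C)

Delta stops at 30.0% with catalyst at 100%, reagent at 2.93% and 0.0149 M of self-condensation product. At the kink, alpha has counted 1.02 fill times; the curve marks 32.0%, and alpha holds 23.6%. Take alpha's neighbour with 0.31 M of reagent, 1.24 equiv: starting material is now the limiting one, so the ceiling is the whole of its charge while the slope still rises with reagent, the count becomes 1.44, and the mark becomes 76.4% of the starting material charged. That neighbour gives less: 44.8% of target, with 54% of starting material and 16% of reagent left.

The runs are calculated with made-up constants, and the scatter is random.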